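**Retrosynthetic overview**
1. Ring: the only ring, the trans-oxirane, is not built in the route. It is carried in as racemic 2-heptyloxirane 1 and resolved to (R)-2, which already holds C10.
2. Key disconnection C8–C9: the oxirane CH2 carbon of 2 (normally an electrophile) is used as a nucleophile against the electrophilic propargylic carbon of bromide 3, through oxiranyllithium 4, to give 5. This one bond sets C9 trans to the heptyl group.
3. Diyne C5–C6: bromoalkyne 6 (from 5) is coupled with the (S)-enantiomer 8 of pent-1-en-4-yn-3-ol 7, which brings in C3, to give 9.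
4. Ester C–O last: 9 plus linoleic acid 10 (activated as 11) gives target 12.

Assumption: the SMILES is taken literally, so C3 is S and the oxirane is trans with C9 and C10 both R (not the cis-epoxide of natural panaxydol); C1–C17 number the heptadecenediyne chain.

**Step 1**
Reactants: 1 rac-2-heptyloxirane (1,2-epoxynonane)
Product: 2 (2R)-2-heptyloxirane
Conditions: (R,R)-(salen)Co(OAc) (0.5 mol%; salen = N,N'-bis(3,5-di-tert-butylsalicylidene)cyclohexane-1,2-diamine dianion), H2O (0.55 equiv), THF (minimal), 0 °C to rt, 18 h; distil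
Reagents that add atoms: none
Why: Jacobsen hydrolytic kinetic resolution; the (R,R) salen complex of trivalent cobalt hydrates the (S)-epoxide at its terminal carbon far faster, so (R)-2 is recovered in high ee and fixes C10.

**Step 2**
Reactants: 2 (2R)-2-heptyloxirane; 3 (3-bromoprop-1-yn-1-yl)trimethylsilane
Product: 5 trimethyl{3-[(2R,3R)-3-heptyloxiran-2-yl]prop-1-yn-1-yl}silane, via (2R,3R)-3-heptyloxiran-2-yllithium 4 (not isolated)
Conditions: sBuLi (1.3 equiv), (−)-sparteine (1.3 equiv), Et2O, −90 °C, 2 h; then 3 (2.0 equiv), −90 to −50 °C; MeOH quench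
Reagents that add atoms: none
Why: Proposed new method: diamine-ligated sBuLi removes the oxirane CH2 proton trans to the heptyl group (the known lithiation of terminal epoxides, so far trapped with silyl, stannyl and carbonyl electrophiles) to give the configurationally stable α-oxygenated carbanion 4, which should displace the primary propargylic bromide of 3 by SN2 with retention at the carbanion carbon, so the new C8–C9 bond lies trans to heptyl (C9 = R) while C10 is untouched; the silyl cap removes the acidic alkyne C–H and disfavours SN2' attack; the closest known reactions are this electrophile trapping of lithiated terminal epoxides and the alkylation of silyl- or sulfonyl-stabilised oxiranyl anions with alkyl halides and triflates.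

**Step 3**
Reactants: 5 trimethyl{3-[(2R,3R)-3-heptyloxiran-2-yl]prop-1-yn-1-yl}silane
Product: 6 (2R,3R)-2-(3-bromoprop-2-yn-1-yl)-3-heptyloxirane
Conditions: NBS (1.2 equiv), AgNO3 (10 mol%), acetone, rt, dark, 2 h
Reagents that add atoms: N-bromosuccinimide (NBS), O=C1CCC(=O)N1Br
Why: Silver-catalysed bromodesilylation; Ag+ turns the alkynylsilane into a silver acetylide that NBS brominates under near-neutral conditions, leaving the 2,3-dialkyl oxirane and both stereocentres untouched.

**Step 4**
Reactants: 7 rac-pent-1-en-4-yn-3-ol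
Product: 8 (3S)-pent-1-en-4-yn-3-ol
Conditions: Ti(OiPr)4 (15 mol%), L-(+)-diisopropyl tartrate (18 mol%), tBuOOH (0.6 equiv, in isooctane), 4 Å sieves, CH2Cl2, −20 °C, to about 60% conversion; chromatography (pentane/Et2O), bulb-to-bulb distillation
Reagents that add atoms: none
Why: Sharpless kinetic resolution of a secondary allylic alcohol (close to the epoxidation of penta-1,4-dien-3-ol); with L-(+)-tartrate the (R)-enantiomer is epoxidised faster and the (S)-alcohol, the future C3, is recovered.

**Step 5**
Reactants: 6 (2R,3R)-2-(3-bromoprop-2-yn-1-yl)-3-heptyloxirane; 8 (3S)-pent-1-en-4-yn-3-ol (1.5 equiv)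
Product: 9 (3S)-8-[(2R,3R)-3-heptyloxiran-2-yl]oct-1-ene-4,6-diyn-3-ol
Conditions: CuCl (10 mol%), NH2OH·HCl (20 mol%), n-BuNH2 (30% in water), Et2O, 0 °C, 1 h, dark
Reagents that add atoms: none
Why: Cadiot–Chodkiewicz coupling; the copper acetylide of 8 couples with the 1-bromoalkyne 6 to form C5–C6 at 0 °C, where the free alcohol, the oxirane and the three stereocentres are unaffected.

**Step 6**
Reactants: 9 (3S)-8-[(2R,3R)-3-heptyloxiran-2-yl]oct-1-ene-4,6-diyn-3-ol; 10 linoleic acid ((9Z,12Z)-octadeca-9,12-dienoic acid, 1.2 equiv)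
Product: 12 (3S)-8-[(2R,3R)-3-heptyloxiran-2-yl]oct-1-ene-4,6-diyn-3-yl (9Z,12Z)-octadeca-9,12-dienoate, via O-linoleoyl-N,N'-dicyclohexylisourea 11 (not isolated)
Conditions: DCC (1.3 equiv), DMAP (0.1 equiv), CH2Cl2, 0 °C to rt, argon, dark
Reagents that add atoms: none
Why: Steglich esterification; acyl transfer through the O-acylisourea and acylpyridinium takes place at oxygen under neutral conditions, so C3 keeps its S configuration and the skipped Z,Z-diene, the diyne and the oxirane are not touched.

**Compound list**
1 | rac-2-heptyloxirane (1,2-epoxynonane) | CCCCCCCC1CO1 | starting material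
2 | (2R)-2-heptyloxirane | C1O[C@@H]1CCCCCCC | intermediate
3 | (3-bromoprop-1-yn-1-yl)trimethylsilane | C[Si](C)(C)C#CCBr | starting material
4 | (2R,3R)-3-heptyloxiran-2-yllithium (sparteine-ligated, not isolated) | [Li][C@H]1O[C@@H]1CCCCCCC | intermediate
5 | trimethyl{3-[(2R,3R)-3-heptyloxiran-2-yl]prop-1-yn-1-yl}silane | C[Si](C)(C)C#CC[C@H]1O[C@@H]1CCCCCCC | intermediate
6 | (2R,3R)-2-(3-bromoprop-2-yn-1-yl)-3-heptyloxirane | BrC#CC[C@H]1O[C@@H]1CCCCCCC | intermediate
7 | rac-pent-1-en-4-yn-3-ol | C=CC(O)C#C | starting material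
8 | (3S)-pent-1-en-4-yn-3-ol | C=C[C@@H](C#C)O | intermediate
9 | (3S)-8-[(2R,3R)-3-heptyloxiran-2-yl]oct-1-ene-4,6-diyn-3-ol | C=C[C@@H](C#CC#CC[C@H]1O[C@@H]1CCCCCCC)O | intermediate
10 | linoleic acid, (9Z,12Z)-octadeca-9,12-dienoic acid | OC(=O)CCCCCCC/C=C\C/C=C\CCCCC | starting material
11 | O-linoleoyl-N,N'-dicyclohexylisourea (not isolated) | C1CCCCC1N=C(NC1CCCCC1)OC(=O)CCCCCCC/C=C\C/C=C\CCCCC | intermediate
12 | (3S)-8-[(2R,3R)-3-heptyloxiran-2-yl]oct-1-ene-4,6-diyn-3-yl (9Z,12Z)-octadeca-9,12-dienoate | C=C[C@@H](C#CC#CC[C@H]1O[C@@H]1CCCCCCC)OC(=O)CCCCCCC/C=C\C/C=C\CCCCC | target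

**Totals**
Total steps: 6. Longest linear sequence: 5 steps (steps 1, 2, 3, 5, 6; 1 → 2 → 5 → 6 → 9 → 12). Step 4 is a one-step side branch.

**Steps most likely to fail, each with one fallback**

Step 2 (alkylation of the oxiranyllithium). The anion may instead take a proton from 3 or from the propargylic C8–H of 5 (followed by β-opening of the oxirane), undergo Br/Li exchange, or decay as a carbenoid above about −80 °C. The fallback sets out from 2 and comes back at 5; it is two steps longer. Compound 2 is lithiated as in step 2, but the anion is trapped with a carbonyl electrophile, the class for which this lithiation is established. DMF gives (2S,3R)-3-heptyloxirane-2-carbaldehyde F1, which is reduced without isolation (NaBH4, MeOH, −40 to 0 °C) to [(2R,3R)-3-heptyloxiran-2-yl]methanol F2. Tf2O and 2,6-lutidine in CH2Cl2 at −78 °C give [(2R,3R)-3-heptyloxiran-2-yl]methyl trifluoromethanesulfonate F3. LiC≡CSiMe3 in THF/DMPU at −78 °C then displaces the primary triflate by SN2, without touching the oxirane, to give 5. The C8–C9 bond still comes from the oxiranyl anion; C7–C8 becomes an ordinary acetylide alkylation.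

Step 4 (Sharpless kinetic resolution of 7). The selectivity factor may be modest because ethynyl is a small group, the monosubstituted electron-poor alkene epoxidises slowly, and 8 is volatile and water-soluble. The fallback sets out from racemic 7 (together with 6) and comes back at 9. Racemic 7 is coupled directly with 6 under the conditions of step 5 to give the 1:1 C3-epimer mixture (3RS)-8-[(2R,3R)-3-heptyloxiran-2-yl]oct-1-ene-4,6-diyn-3-ol F4. Pseudomonas cepacia lipase with vinyl acetate in hexane at 30 °C should then acetylate the (3R)-epimer (long diynyl chain as the large group, vinyl as the medium group, Kazlauskas rule) to (3R)-8-[(2R,3R)-3-heptyloxiran-2-yl]oct-1-ene-4,6-diyn-3-yl acetate F5. The non-volatile (3S)-alcohol 9 is left and separated by chromatography.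

Step 3 (silver-catalysed bromodesilylation next to the oxirane). Ag+ may open the oxirane, and 6 may not survive concentration. The fallback sets out from 5 (together with 8) and comes back at 9; it is one step longer and swaps the roles of the coupling partners. K2CO3 in MeOH at 0 °C gives (2R,3R)-2-heptyl-3-(prop-2-yn-1-yl)oxirane F6. The bromine is placed on the other partner: 8 with NBS and AgNO3 (10 mol%) in acetone gives (3S)-5-bromopent-1-en-4-yn-3-ol F7, used cold without purification. Cadiot–Chodkiewicz coupling of F6 with F7 (CuCl, NH2OH·HCl, aqueous n-BuNH2, Et2O, 0 °C) gives 9.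

**Further compounds**
F1 | step 2 | (2S,3R)-3-heptyloxirane-2-carbaldehyde | O=C[C@H]1O[C@@H]1CCCCCCC
F2 | step 2 | [(2R,3R)-3-heptyloxiran-2-yl]methanol | OC[C@H]1O[C@@H]1CCCCCCC
F3 | step 2 | [(2R,3R)-3-heptyloxiran-2-yl]methyl trifluoromethanesulfonate | FC(F)(F)S(=O)(=O)OC[C@H]1O[C@@H]1CCCCCCC
F4 | step 4 | (3RS)-8-[(2R,3R)-3-heptyloxiran-2-yl]oct-1-ene-4,6-diyn-3-ol (1:1 C3 epimers) | C=CC(O)C#CC#CC[C@H]1O[C@@H]1CCCCCCC
F5 | step 4 | (3R)-8-[(2R,3R)-3-heptyloxiran-2-yl]oct-1-ene-4,6-diyn-3-yl acetate | C=C[C@H](C#CC#CC[C@H]1O[C@@H]1CCCCCCC)OC(C)=O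
F6 | step 3 | (2R,3R)-2-heptyl-3-(prop-2-yn-1-yl)oxirane | C#CC[C@H]1O[C@@H]1CCCCCCC
F7 | step 3 | (3S)-5-bromopent-1-en-4-yn-3-ol | C=C[C@@H](C#CBr)O
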